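**Retrosynthetic overview**
1. C3'–OH last: face-selective oxidation of the β-diketone enol of the complete tetracycle.
2. Rings C and D (the bicyclo[3.3.1] core) by a two-bond (3+3) union instead of a polyene cyclisation: C8–C1' by cation–olefin closure onto a dearomatised orsellinate, C5'–C11 by catalyst-controlled alkylative dearomatisation of methyl 3,5-dimethylorsellinate with an enantiopure bicyclic allylic bromide.
3. Ring A is made as the 3,4-seco lactone directly, without a Baeyer–Villiger step: ring-closing metathesis (C1=C2) between an acrylate on the C4 tertiary alcohol and a propenyl group on C10.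
4. Ring B, C5 and C10 come from (S)-carvone (C5 from the pool, C10 by double α'-alkylation, C4 from the isopropenyl group); C11 by Stille hydroxymethylation of the C9 enol triflate.
5. Order of ring formation: B (pool) → A (metathesis) → aromatic D precursor made separately → C closes last and turns D into the bridged bicycle.

Assumption: atoms are numbered as in the natural product (C1–C11 terpenoid part; C1'–C6' orsellinate ring with CO2Me on C1', CH3 and C11 on C5', the exocyclic CH2 on C6'), and of the two pseudoenantiomeric cinchona catalysts the one that gives the drawn C5' configuration in step 12 is used.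

**Route**

Step 1
Reactants: 1 (S)-(+)-carvone
Product: 3 (5S)-2,6-dimethyl-5-(prop-1-en-2-yl)cyclohex-2-en-1-one (6-methylcarvone; C6 epimers), via lithium dienolate 2 (not isolated)
Conditions: LiN(i-Pr)2, THF, −78 °C; then MeI, −78 to 0 °C
Reagents that add atoms: iodomethane, CI
Why: Kinetic α'-deprotonation of the enone and SN2 methylation (enolate alkylation); the new C6 centre need not be controlled because it is planarised again in step 2.

Step 2
Reactants: 3 6-methylcarvone
Product: 5 (5R,6R)-2,6-dimethyl-6-(prop-2-en-1-yl)-5-(prop-1-en-2-yl)cyclohex-2-en-1-one, via lithium dienolate 4 (not isolated)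
Conditions: LiN(i-Pr)2, THF, −78 °C; then allyl bromide, DMPU, −78 °C to rt
Reagents that add atoms: allyl bromide, C=CCBr
Why: Enolate alkylation in which the allyl group enters anti to the adjacent isopropenyl group, so the ring methyl (future C10 methyl) ends cis to the C5 side chain and the quaternary C10 centre is set by the carvone stereocentre.

Step 3
Reactants: 5 6-allyl-6-methylcarvone
Product: 6 (5R,6R)-2,6-dimethyl-6-[(E)-prop-1-en-1-yl]-5-(prop-1-en-2-yl)cyclohex-2-en-1-one
Conditions: RuHCl(CO)(PPh3)3 (5 mol%), toluene, 80 °C
Reagents that add atoms: none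
Why: Ruthenium hydride olefin isomerisation (hydrometalation/β-hydride elimination) moves only the monosubstituted terminal alkene one position to the E-propenyl group needed for the later metathesis, and no stereocentre is touched.

Step 4
Reactants: 6 propenyl enone
Product: 8 (5R,6R)-2,6-dimethyl-6-[(E)-prop-1-en-1-yl]-5-(prop-1-en-2-yl)cyclohex-1-en-1-yl trifluoromethanesulfonate, via lithium enolate 7 (not isolated)
Conditions: LiBH(s-Bu)3, THF, −78 °C; then PhNTf2, −78 to 0 °C
Reagents that add atoms: N-phenyl-bis(trifluoromethanesulfonimide), O=S(=O)(N(c1ccccc1)S(=O)(=O)C(F)(F)F)C(F)(F)F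
Why: Conjugate hydride reduction of the enone gives the enolate regiospecifically and O-triflation traps it as the tetrasubstituted C8=C9 enol triflate, so no new stereocentre is created.

Step 5
Reactants: 8 enol triflate
Product: 9 (5S,6R)-5-(2-hydroxypropan-2-yl)-2,6-dimethyl-6-[(E)-prop-1-en-1-yl]cyclohex-1-en-1-yl trifluoromethanesulfonate
Conditions: Co(acac)2 (20 mol%), PhSiH3, O2 (1 atm), THF, rt
Reagents that add atoms: dioxygen, O=O
Why: Mukaiyama hydration (hydrogen-atom transfer from a cobalt hydride, O2 capture, reduction) is Markovnikov and selective for the 1,1-disubstituted isopropenyl group over the 1,2-disubstituted propenyl group and the electron-poor enol triflate, giving the C4 tertiary alcohol without a new stereocentre.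

Step 6
Reactants: 9 tertiary alcohol
Product: 10 acrylate ester of 9 (O-acryloyl on the tertiary C4 oxygen)
Conditions: acryloyl chloride, Et3N, DMAP (cat.), CH2Cl2, 0 °C to rt
Reagents that add atoms: acryloyl chloride, C=CC(=O)Cl
Why: DMAP-catalysed O-acylation of the only hydroxyl group installs C2 and C3 of ring A.

Step 7
Reactants: 10 acrylate
Product: 11 (5S,10R) bicyclic lactone triflate: seven-membered α,β-unsaturated lactone (O–C3(=O)–C2H=C1H, CMe2 at C4) trans-fused at C5/C10 to the cyclohexene carrying 8-CH3, 9-OTf and 10-CH3
Conditions: second-generation Hoveyda–Grubbs catalyst (10 mol%), toluene (2 mM), 100 °C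
Reagents that add atoms: none
Why: Ring-closing metathesis between the acrylate and the propenyl group (propene is lost) closes ring A as the cis-enoate lactone, helped by the gem-dimethyl group and the trans-diequatorial placement of the two arms, with no stereocentre formed.

Step 8
Reactants: 11 lactone triflate
Product: 12 (5S,10R) allylic alcohol: as 11 with CH2OH (C11) on C9 in place of OTf
Conditions: Pd(PPh3)4 (10 mol%), LiCl, Bu3SnCH2OH, 1,4-dioxane, 100 °C
Reagents that add atoms: (tributylstannyl)methanol, CCCC[Sn](CCCC)(CCCC)CO
Why: Migita–Kosugi–Stille coupling (oxidative addition of the enol triflate to zerovalent palladium, transfer of the hydroxymethyl group from tin, reductive elimination) installs C11 on the tetrasubstituted alkene without touching the enoate.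

Step 9
Reactants: 12 allylic alcohol
Product: 13 (5S,10R) allylic bromide: as 12 with CH2Br
Conditions: CBr4, PPh3, CH2Cl2, 0 °C
Reagents that add atoms: tetrabromomethane, BrC(Br)(Br)Br
Why: Appel bromination converts the primary allylic alcohol into the SN2-reactive bromide under neutral conditions.

Step 10
Reactants: 14 methyl 2,4-dihydroxy-3,6-dimethylbenzoate (methyl atratate)
Product: 15 methyl 5-formyl-2,4-dihydroxy-3,6-dimethylbenzoate
Conditions: MgCl2, Et3N, (CH2O)n, MeCN, reflux
Reagents that add atoms: formaldehyde (as paraformaldehyde), C=O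
Why: Casnati–Skattebøl ortho-formylation, in which the magnesium phenoxide directs formaldehyde to the only free ring position (ortho to the 4-OH) and a second formaldehyde oxidises the benzylic alkoxide by hydride transfer.

Step 11
Reactants: 15 aldehyde
Product: 16 methyl 2,4-dihydroxy-3,5,6-trimethylbenzoate (methyl 3,5-dimethylorsellinate)
Conditions: H2 (1 atm), Pd/C, AcOH, rt
Reagents that add atoms: none
Why: Catalytic hydrogenolysis of the ortho-hydroxybenzaldehyde (via the benzylic alcohol) reduces CHO to the aryl methyl group.

Step 12
Reactants: 13 allylic bromide and 16 methyl 3,5-dimethylorsellinate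
Product: 18 (5S,10R,5'R) methyl 6-hydroxy-2,3,5-trimethyl-4-oxo-3-[(ring A/B unit)methyl]cyclohexa-1,5-diene-1-carboxylate (C5'-alkylated dearomatised orsellinate), via caesium phenoxide 17 (not isolated)
Conditions: Cs2CO3, N-(9-anthracenylmethyl)cinchonidinium bromide (20 mol%), toluene, −20 to 0 °C
Reagents that add atoms: none
Why: Proposed new method: solid–liquid phase-transfer alkylative dearomatisation in which the 4-phenoxide is C-alkylated by the primary allylic bromide (SN2) at the methyl-bearing ortho carbon C5', where the quaternary product cannot rearomatise, while the chiral cinchonidinium cation ion-paired to the phenoxide oxygen shields one face of the planar anion so that the C5' centre is set by the catalyst and not by the remote centres of 13; the closest known reaction types are base-mediated alkylative dearomatisation of orsellinate and acylphloroglucinol esters with allylic bromides and cinchona phase-transfer-catalysed asymmetric alkylation and dearomatisation–annulation of prochiral enolates.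

Step 13
Reactants: 18 dearomatised orsellinate
Product: 19 3'-deoxy precursor of the target (2'-enol form; C5 S, C8 S, C9 S, C10 S, C1' R, C5' R)
Conditions: SnCl4, CH2Cl2, −78 to −20 °C
Reagents that add atoms: none
Why: Biomimetic cation–olefin cyclisation in which SnCl4 bound to the enolised β-keto ester acts as a Lewis-acid-assisted Brønsted acid and protonates C9 of the tetrasubstituted alkene on the face opposite the axial C10 methyl, and the C8 cation is then captured through a chair transition state by C1' of the exocyclic dienol (formed by dienolisation of the C6' methyl, which becomes the C6'=CH2 group), also from the face opposite the C10 methyl, giving the trans B/C junction (C8 methyl cis to the C10 methyl, C9–H trans to both) and, because the C4' bridge must be 1,3-diaxial on the fixed C5' centre, a single configuration at C1', while any O-cyclised enol ether re-ionises and funnels to the C–C product.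

Step 14
Reactants: 19 enol diketone
Product: 20 the target natural product (3'S tertiary alcohol)
Conditions: dimethyldioxirane, acetone/CH2Cl2, −78 to 0 °C
Reagents that add atoms: dimethyldioxirane, CC1(C)OO1
Why: Epoxidation of the electron-rich enol double bond (Rubottom-type α-hydroxylation of the β-diketone) from the convex face, syn to the C6' methylidene bridge and away from the C11–C9–C8 bridge with its axial C9–H, sets C3' (S), while the hindered exocyclic alkene and the unsaturated lactone are not attacked at low temperature.

**Compound list**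

1 | (S)-(+)-carvone, (5S)-2-methyl-5-(prop-1-en-2-yl)cyclohex-2-en-1-one | CC1=CC[C@@H](CC1=O)C(C)=C | starting material
2 | lithium cross-conjugated dienolate of 1 (O–C1=C6, C2=C3) | [Li+].[O-]C1=C[C@@H](C(C)=C)CC=C1C | intermediate (not isolated)
3 | (5S)-2,6-dimethyl-5-(prop-1-en-2-yl)cyclohex-2-en-1-one, C6 epimers | CC1=CC[C@@H](C(C)C1=O)C(C)=C | intermediate
4 | lithium dienolate of 3 | [Li+].[O-]C1=C(C)[C@@H](C(C)=C)CC=C1C | intermediate (not isolated)
5 | (5R,6R)-2,6-dimethyl-6-(prop-2-en-1-yl)-5-(prop-1-en-2-yl)cyclohex-2-en-1-one (allyl trans to isopropenyl) | O=C1C(C)=CC[C@H](C(C)=C)[C@@]1(C)CC=C | intermediate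
6 | (5R,6R)-2,6-dimethyl-6-[(E)-prop-1-en-1-yl]-5-(prop-1-en-2-yl)cyclohex-2-en-1-one | O=C1C(C)=CC[C@H](C(C)=C)[C@@]1(C)/C=C/C | intermediate
7 | lithium enolate from 1,4-reduction of 6 (O–C1=C2) | [Li+].[O-]C1=C(C)CC[C@H](C(C)=C)[C@@]1(C)/C=C/C | intermediate (not isolated)
8 | (5R,6R)-2,6-dimethyl-6-[(E)-prop-1-en-1-yl]-5-(prop-1-en-2-yl)cyclohex-1-en-1-yl trifluoromethanesulfonate | O=S(=O)(OC1=C(C)CC[C@H](C(C)=C)[C@@]1(C)/C=C/C)C(F)(F)F | intermediate
9 | (5S,6R)-5-(2-hydroxypropan-2-yl)-2,6-dimethyl-6-[(E)-prop-1-en-1-yl]cyclohex-1-en-1-yl trifluoromethanesulfonate | O=S(=O)(OC1=C(C)CC[C@H](C(C)(C)O)[C@@]1(C)/C=C/C)C(F)(F)F | intermediate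
10 | acrylate ester of the tertiary alcohol 9 | O=S(=O)(OC1=C(C)CC[C@H](C(C)(C)OC(=O)C=C)[C@@]1(C)/C=C/C)C(F)(F)F | intermediate
11 | (5S,10R) ring A lactone / ring B enol triflate (trans-fused; 4,4,8,10-tetramethyl, 9-OTf, C1=C2, C8=C9) | O=S(=O)(OC1=C(C)CC[C@H]2[C@@]1(C)C=CC(=O)OC2(C)C)C(F)(F)F | intermediate
12 | (5S,10R) allylic alcohol (C11 CH2OH on C9) | OCC1=C(C)CC[C@H]2[C@@]1(C)C=CC(=O)OC2(C)C | intermediate
13 | (5S,10R) allylic bromide (C11 CH2Br on C9) | BrCC1=C(C)CC[C@H]2[C@@]1(C)C=CC(=O)OC2(C)C | intermediate
14 | methyl 2,4-dihydroxy-3,6-dimethylbenzoate | COC(=O)c1c(C)cc(O)c(C)c1O | starting material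
15 | methyl 5-formyl-2,4-dihydroxy-3,6-dimethylbenzoate | COC(=O)c1c(C)c(C=O)c(O)c(C)c1O | intermediate
16 | methyl 2,4-dihydroxy-3,5,6-trimethylbenzoate | COC(=O)c1c(C)c(C)c(O)c(C)c1O | intermediate
17 | caesium 4-phenoxide of 16 | [Cs+].COC(=O)c1c(C)c(C)c([O-])c(C)c1O | intermediate (not isolated)
18 | (5S,10R,5'R) C5'-alkylated dearomatised orsellinate (C5' bears CH3 and C11; C4'=O; C2'-OH enol; C1'=C6') | CC1=C(C(=O)OC)C(O)=C(C)C(=O)[C@]1(C)CC1=C(C)CC[C@H]2[C@@]1(C)C=CC(=O)OC2(C)C | intermediate
19 | 3'-deoxy precursor of the target, 2'-enol form | C=C1[C@@]2(C)C[C@H]3[C@]4(C)C=CC(=O)OC(C)(C)[C@H]4CC[C@]3(C)[C@]1(C(=O)OC)C(O)=C(C)C2=O | intermediate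
20 | target natural product (5S,8S,9S,10S,1'R,3'S,5'R): ring A unsaturated ε-lactone, C6' methylidene, C1' CO2Me, 2',4'-dioxo, 3'-OH | C=C1[C@@]2(C)C[C@H]3[C@]4(C)C=CC(=O)OC(C)(C)[C@H]4CC[C@]3(C)[C@]1(C(=O)OC)C(=O)[C@@](C)(O)C2=O | target

**Step count and risks**

Total: 14 steps. Longest linear sequence: 12 steps (steps 1–9 and 12–14 from carvone); steps 10–11 make the aromatic partner in parallel.

The three steps most likely to fail:

Step 12 (alkylative dearomatisation). Risks are O-alkylation, alkylation at C3' instead of C5', and incomplete face control by the ammonium ion pair. The fallback sets out from 12 and comes back at 18. Alcohol 12 is acylated with methyl chloroformate and pyridine to the allylic methyl carbonate F1. F1 and 16 are then coupled by a Tsuji–Trost reaction with zerovalent palladium (Pd2(dba)3 and the DACH-phenyl Trost ligand, CH2Cl2, rt). In this π-allyl route any aryl allyl ether is re-ionised and funnels to the C-allylated dienone, and the face is controlled by the chiral ligand on palladium instead of by an ion pair. If neither catalyst gives useful selectivity, the two C5' epimers are diastereomers and are separated at 18; the wrong epimer cannot close the bicycle in step 13.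

Step 13 (ring C closure). Risks are kinetic O-cyclisation through O4', loss of the allyl group from C5' under acid, and ionisation of the tertiary lactone C–O bond. The fallback sets out from 18 and comes back at 19. Catalytic TfOH in CH2Cl2 at −40 °C is used to form the kinetic product deliberately, the O-cyclised dihydropyran vinylogous ester F2 (C8–O4' bond). F2 is then treated with Me2AlCl at −78 °C. The oxophilic aluminium ionises the tertiary C8–O bond to a contact pair of C8 cation and aluminium diketonate; the tethered cation is recaptured at C1' of the ester dienol (the C6' methyl becoming the methylidene), a formal O-to-C rearrangement under aprotic conditions that gives 19.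

Step 7 (ring-closing metathesis). The risk is that the acrylate of a tertiary alcohol and a propenyl group on a quaternary carbon do not close. The fallback sets out from 9 and comes back at 11. Alcohol 9 is esterified with diethylphosphonoacetic acid (DCC, DMAP) to the phosphonoacetate F3. Selective ozonolysis of the propenyl group (O3, CH2Cl2, −78 °C; then Me2S) gives the C10 aldehyde F4. An intramolecular Horner–Wadsworth–Emmons reaction (LiCl, i-Pr2NEt, MeCN) then closes ring A to 11, the ring enforcing the cis alkene.

Further compounds
F1 | step 12 | (5S,10R) allylic methyl carbonate of 12 | COC(=O)OCC1=C(C)CC[C@H]2[C@@]1(C)C=CC(=O)OC2(C)C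
F2 | step 13 | O-cyclised vinylogous ester (C8–O4' ether; C4'=C3', C2'=O, C1'=C6') | CC1=C(C(=O)OC)C(=O)C(C)=C2O[C@@]3(C)CC[C@@H]4C(C)(C)OC(=O)C=C[C@@]4(C)[C@@H]3C[C@]12C
F3 | step 7 | diethylphosphonoacetate ester of 9 | O=S(=O)(OC1=C(C)CC[C@H](C(C)(C)OC(=O)CP(=O)(OCC)OCC)[C@@]1(C)/C=C/C)C(F)(F)F
F4 | step 7 | C10 aldehyde from ozonolysis of F3 | O=S(=O)(OC1=C(C)CC[C@H](C(C)(C)OC(=O)CP(=O)(OCC)OCC)[C@@]1(C)C=O)C(F)(F)F
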